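Look at the stop first.

| flask | starting material | second substrate | free enzyme | added ligand | impurity | temperature | remark | time |
|---|---|---|---|---|---|---|---|---|
| north-west | 0.16 M | 0.32 M | 2.7 µM | 3.8 µM | 3.5 µM | 25 °C | the very flask that is asked about, followed so far |  |
| south-east | 0.16 M | 0.16 M | 2.7 µM | 3.8 µM | 3.5 µM | 10 °C | run made earlier |  |
| flask | 0.16 M | 0.320 M | 2.7 µM | 3.8 µM | 3.5 µM | 25 °C |  | 4.0 d |

| run | time / h | target / % | starting material / % |
|---|---|---|---|
| north-west | 6.00 | 25.3 | 75.0 |
| north-west | 20.0 | 31.8 | 67.9 |
| north-west | 40.0 | 32.1 | 68.2 |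
| north-west | 60.0 | 32.5 | 67.9 |
| north-west | 72.0 | 32.4 | 68.4 |
| south-east | 0.500 | 2.9 | 97.1 |
| south-east | 1.00 | 5.8 | 94.0 |
| south-east | 2.00 | 9.8 | 90.6 |
| south-east | 4.00 | 15.5 | 84.6 |
| south-east | 8.00 | 22.9 | 77.3 |

(scatter of a reading: 0.3 percentage points)

- dawn: at 4.0 d add free enzyme, 50.0 % of the amount charged, then wait 4.0 d
- spring: at 4.0 d raise the temperature by 25 K, then wait 4.0 d
- midnight: at 4.0 d take out 90 % of the target then present, then wait 4.0 d
- noon: change nothing and wait 4.0 d more

- target, in percent of the starting material first charged, at 4.0 d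
- which option adds most target ("none" when 2 percentage points or less is all one gets) (dawn / spring / midnight / noon / none)
- target present, with what was taken out counted in, in percent of the starting material first charged, after dawn
- target present, with what was taken out counted in, in percent of the starting material first charged, after spring

- target taken out counts as made
- the numbers in the tables scatter with a standard deviation of 0.3 percentage points
- additions bring no volume worth counting

The north-west run is the asked flask itself, and from 40.0 h to 72.0 h its target lies flat at 32.3 % while 68.4 % of the starting material still stands there, so I expect that same figure at 4.0 d. The south-east run, colder, is at 22.9 % and still climbing at 8.00 h, and I read the flat stretch as dead catalyst, not a reached balance.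

The bench rule for a dead catalyst is the turnover number: each enzyme makes a set amount of target before it dies, so the yield goes with the enzyme charged, and dawn should give

target after dawn = plateau × (1 + added share) = 48.5 %

That rule is honest only while the killer outlasts every enzyme, and I take the impurity to be the killer, one enzyme for each impurity, so I hold the two charges against each other:

cover now = [free enzyme] / [impurity] = 0.771

cover after dawn = 1.16

The cover, enzyme charged over impurity charged, stands below one in this flask, so I expect the enzyme to die with impurity to spare and the rule to hold up to the stop. After dawn it stands above one, and there I expect the rule to end, with the enzyme that outlasts the impurity going on working. So I commit to dawn, well above 48.5 %, and expect no gain from waiting, heating or taking target out.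

The forecast gives 32.3 % for now, dawn as best, 45 % after dawn and 32.4 % after spring, and it expects “more if some outlasts the remaining impurity”. On dawn my reckoning stands above its figure.

The flask gives 32.2 % at 4.0 d, dawn as best with a gain of 55 percentage points, 87.0 % after dawn and 32.2 % after spring.

    free enzyme → unfolded enzyme (k = 0.00837 h⁻¹, Ea = 246 kJ mol⁻¹)
    starting material + free enzyme ⇌ complex A (K = 11.0 M⁻¹, k = 1.56 × 10⁶ M⁻¹ h⁻¹, Ea = 42.0 kJ mol⁻¹, ΔH = −53.0 kJ mol⁻¹)
    complex A → free enzyme + target (k = 27700 h⁻¹, Ea = 58.0 kJ mol⁻¹)
    second substrate + free enzyme ⇌ complex B (K = 3.60 M⁻¹, k = 1.06 × 10⁶ M⁻¹ h⁻¹, Ea = 41.0 kJ mol⁻¹, ΔH = −60.0 kJ mol⁻¹)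
    complex B → free enzyme + second product (k = 8090 h⁻¹, Ea = 73.0 kJ mol⁻¹)
    free enzyme + added ligand ⇌ idle complex (K = 5.27 × 10⁵ M⁻¹, k = 1.20 × 10⁶ M⁻¹ h⁻¹, Ea = 35.0 kJ mol⁻¹, ΔH = −26.0 kJ mol⁻¹)
    free enzyme + impurity → spent catalyst A (k = 8.05 × 10⁵ M⁻¹ h⁻¹, Ea = 44.0 kJ mol⁻¹)
    2 complex A → spent catalyst B (k = 1.85 × 10⁵ M⁻¹ h⁻¹, Ea = 36.0 kJ mol⁻¹)
    (constants at 25 °C)

The stop is the work of the path from free enzyme and impurity to spent catalyst A: struck out, this flask reaches >99.9 % at 4.0 d instead of 32.2 %. The cover after dawn was 1.16, and at 96.0 h this flask keeps 29 % of its impurity, which is 1.03 µM, while dawn adds 1.35 µM of enzyme. In the neighbour flask charged with 1.4 × 10⁻⁶ M of impurity the cover is 1.93, above one, so enzyme should outlast the impurity there. Computed, that flask holds 99.2 % target, with 0 % of its impurity left.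

Readings and results stem from a simulated flask for substances that don't exist, noise included.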